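- Decide first to follow one ratio instead of two curves: the late ratio, [complex with one exchanged]/[starting complex], pooled over the readings from 8.00 min on.

| setting | cedar | elm | maple | green | ochre | red |
|---|---|---|---|---|---|---|
| starting complex | 0.20 M | 0.20 M | 0.20 M | 0.20 M | 0.20 M | 0.20 M |
| incoming ligand | 0.66 equiv | 1.9 equiv | 3.8 equiv | 0.800 equiv | 1.50 equiv | 4.00 equiv |
| remark | run made earlier | run made earlier | run made earlier |  |  |  |
| time |  |  |  | 15 min | 15 min | 15 min |

| run | time / min | complex with one exchanged / % | starting complex / % |
|---|---|---|---|
| cedar | 1.33 | 16.1 | 53.6 |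
| cedar | 2.50 | 16.1 | 44.3 |
| cedar | 4.00 | 14.0 | 38.9 |
| cedar | 8.00 | 11.2 | 30.0 |
| cedar | 15.0 | 6.9 | 18.9 |
| elm | 1.33 | 16.3 | 22.0 |
| elm | 4.00 | 14.8 | 13.7 |
| elm | 8.00 | 12.8 | 9.8 |
| elm | 10.0 | 11.2 | 8.4 |
| elm | 15.0 | 12.1 | 7.1 |
| maple | 1.33 | 6.0 | 6.9 |
| maple | 4.00 | 3.4 | 1.8 |
| maple | 8.00 | 0 | 0 |
| maple | 10.0 | 3.4 | 0.4 |
| maple | 15.0 | 2.4 | 0.6 |

(standard deviation of a reading: 1 percentage point)



* amount of complex with one exchanged at the end, in percent of the starting complex charged, for each flask in turn (green, ochre, red)

- Turn the time first. By hand, if both complexes drain together, their ratio stands still while each amount falls. In cedar, [starting complex] falls from 30.0 % to 18.9 % while the ratio reads 0.373 and then 0.365, but a scatter of 1 percentage point on each reading could hide a drift there, and in elm the ratio reads 1.31 and then 1.70. So the readings don't show a constant ratio; I freeze it only as a rough working value, pooled to thin the scatter, and if the rise in elm is real, the pooled value falls short of the end ratio.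
- Turn the charge next. By hand, more incoming ligand should raise the ratio and shrink [starting complex], so their product should peak in between. The pooled ratios read 0.370 in cedar, 1.43 in elm and 5.80 in maple.
- My reckoning interpolates both factors in the charge. For ochre, the late ratio expected at its charge is 1.09; [starting complex] is 10.9 %, giving 11.9 %. For green, 0.489 times 17.6 % gives 8.61 %. For red I keep maple's ratio, but maple's [starting complex] reads 0.6 % with a scatter of 1 point, so I commit to no product there.
- The forecast interpolates the amount directly and says 8.5 %, 12 % and 2 %: “The once-exchanged complex is an intermediate, so its amount peaks at intermediate charge.”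
- The flasks give 9.06 %, 11.0 % and 0.909 % for green, ochre and red.

    complex with three exchanged + incoming ligand ⇌ leaving ligand + complex with four exchanged (K = 0.690, k = 0.350 L mol⁻¹ s⁻¹)
    crystals ⇌ leaving ligand, rate k2*(cs2 - [leaving ligand]) while solid is left; crystals form when [leaving ligand] > cs2 (solubility = 6.10 mM, k = 0.300 s⁻¹)
    complex with one exchanged + incoming ligand ⇌ leaving ligand + complex with two exchanged (K = 0.530, k = 0.260 L mol⁻¹ s⁻¹)
    starting complex + incoming ligand ⇌ leaving ligand + complex with one exchanged (K = 0.390, k = 0.130 L mol⁻¹ s⁻¹)
    complex with two exchanged + incoming ligand ⇌ leaving ligand + complex with three exchanged (K = 0.0960, k = 0.270 L mol⁻¹ s⁻¹)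
    starting complex + complex with one exchanged → side product (k = 0.0430 L mol⁻¹ s⁻¹)

- In ochre, the back reaction of leaving ligand with complex with one exchanged and the loss to side product act together: complex with one exchanged stands at 11.0 %, against 22.7 % without that back reaction and 25.0 % without that loss. With the first exchange running both ways (a pre-equilibrium), the ratio should be 0.39[incoming ligand]/[leaving ligand], which gives 1.24 for ochre, whose end ratio is 1.30 against the expected 1.09. For red, the same expression gives 5.28, and its end ratio is 5.29.

(All runs stem from a simulated flask from invented constants; scatter was added.)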